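In the lactone ring (O2–C1–C8a–C4a–C4–C3), C3 with its oxygen O2 is a masked aldehyde C=O, and C4–C4a–C8a–C1 is the skeleton of a homophthalic anhydride whose C4 is a carbon acid; this pairing lets one aldol–lactonisation build the ring.
Retrosynthesis: the phenol is silylated, a carboxyl group is put back on C4, and then C3–C4 and O2–C1 are cut together, giving 8-silyloxyhomophthalic anhydride and (2E,4E)-octadeca-2,4-dienal.
The dienal is cut at its C4=C5 bond (vinylogous Horner–Wadsworth–Emmons) to tetradecanal and a C4 phosphonate; the anhydride goes back through the diacid to 2-methoxy-6-methylbenzoic acid by cutting the benzylic C–CO2H bond.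
Forward: the benzene ring is bought and the anhydride ring is made as a temporary ring. In the key step the complete C17 dienyl chain is joined while the anhydride ring opens and the lactone ring closes. Radical loss of the C4 carboxyl and desilylation finish the synthesis.
Stereochemistry: C3 (R), the only stereocentre, is set in the key step by a cinchona squaramide catalyst that selects the aldehyde face. C4 is transient. Both E alkenes come from the olefination and are carried through.

Key step: step 8

Atom numbers throughout are those of the target lactone: C1 (carbonyl), O2, C3, C4, C4a, C5–C8, C8a.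
Catalyst Q is the squaramide of 9-amino-9-deoxy-epi-quinine with 3,5-bis(trifluoromethyl)aniline, 3-{[3,5-bis(trifluoromethyl)phenyl]amino}-4-{[(8S,9S)-6'-methoxycinchonan-9-yl]amino}cyclobut-3-ene-1,2-dione.
Assumption: Q is taken to give the C3 configuration drawn for the key-step acid; if the first run shows the opposite sense, the quinidine-derived pseudoenantiomer is used in the same step.
The C3 descriptor is S in the C4-carboxylated compounds and R after decarboxylation, through CIP priority only; the spatial arrangement is the same.

Step 1
Reactants: 1 2-methoxy-6-methylbenzoic acid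
Product: 3 2-(carboxymethyl)-6-methoxybenzoic acid (3-methoxyhomophthalic acid), via methyl half-ester 2 (not isolated)
Conditions: LiN(i-Pr)2 (3.5 equiv), THF, −78 °C; (MeO)2CO, −78 to 20 °C; H2O, 20 °C; aq HCl
Reagents that add atoms: dimethyl carbonate COC(=O)OC; water O
Why: Lateral (benzylic) lithiation of the lithium benzoate gives a dianion that is C-acylated by dimethyl carbonate (lateral carboxylation), the acidic product being deprotonated at once so that it cannot react twice, and the lithium hydroxide formed on adding water saponifies the aliphatic methyl ester in the same flask.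

Step 2
Reactants: 3 2-(carboxymethyl)-6-methoxybenzoic acid
Product: 4 2-(carboxymethyl)-6-hydroxybenzoic acid (3-hydroxyhomophthalic acid)
Conditions: BBr3 (4 equiv), CH2Cl2, −78 to 20 °C; H2O
Reagents that add atoms: none
Why: Aryl methyl ether cleavage by BBr3 (boron binds the ether oxygen and bromide attacks the methyl group in an SN2 step) is routine for anisoles bearing carboxyl groups, and it is placed here because no Lewis acid can be used once the dienylic lactone exists.

Step 3
Reactants: 4 2-(carboxymethyl)-6-hydroxybenzoic acid
Product: 6 2-[(tert-butyldimethylsilyl)oxy]-6-(carboxymethyl)benzoic acid, via tris-silyl derivative 5 (not isolated)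
Conditions: TBSCl (3.5 equiv), imidazole (7 equiv), DMF, 20 °C; then AcOH/THF/H2O, 20 °C
Reagents that add atoms: tert-butyldimethylsilyl chloride CC(C)(C)[Si](C)(C)Cl
Why: Imidazole-mediated silylation caps the phenol and both carboxyl groups, after which the two silyl esters, far more labile to dilute aqueous acid than an aryl silyl ether, are hydrolysed selectively.

Step 4
Reactants: 6 2-[(tert-butyldimethylsilyl)oxy]-6-(carboxymethyl)benzoic acid
Product: 7 8-[(tert-butyldimethylsilyl)oxy]isochromane-1,3-dione (8-silyloxyhomophthalic anhydride; kept dry and used fresh)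
Conditions: DCC (1.05 equiv), CH2Cl2, 0 to 20 °C; filtration
Reagents that add atoms: none
Why: Carbodiimide cyclodehydration, in which the O-acylisourea of one carboxyl group is captured by the neighbouring carboxyl to close the six-membered anhydride under neutral conditions that spare the aryl silyl ether and do not enolise the C4 methylene.

Step 5
Reactants: 8 tetradecanal; 9 triethyl (E)-4-phosphonocrotonate
Product: 10 ethyl (2E,4E)-octadeca-2,4-dienoate
Conditions: LiN(SiMe3)2 (1.1 equiv), 9, THF, −78 °C; then 8, −78 to 0 °C; aq NH4Cl
Reagents that add atoms: none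
Why: Vinylogous Horner–Wadsworth–Emmons olefination, in which the lithium anion of the phosphonate adds through the carbon next to phosphorus and syn-elimination of diethyl phosphate from the equilibrated adduct gives the new 4E double bond while the 2E bond of the reagent is retained.

Step 6
Reactants: 10 ethyl (2E,4E)-octadeca-2,4-dienoate
Product: 11 (2E,4E)-octadeca-2,4-dien-1-ol
Conditions: i-Bu2AlH (2.2 equiv), CH2Cl2, −78 °C; aq potassium sodium tartrate
Reagents that add atoms: none
Why: i-Bu2AlH reduces the conjugated ester to the allylic alcohol by two 1,2-hydride transfers without touching the diene.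

Step 7
Reactants: 11 (2E,4E)-octadeca-2,4-dien-1-ol
Product: 12 (2E,4E)-octadeca-2,4-dienal
Conditions: activated MnO2 (excess), CH2Cl2, 20 °C
Reagents that add atoms: none
Why: MnO2 oxidises allylic alcohols selectively to enals on its surface under neutral conditions, with no over-oxidation and no change of alkene geometry.

Step 8
Reactants: 7 8-[(tert-butyldimethylsilyl)oxy]isochromane-1,3-dione; 12 (2E,4E)-octadeca-2,4-dienal
Product: 14 (3S,4R)-8-[(tert-butyldimethylsilyl)oxy]-3-[(1E,3E)-heptadeca-1,3-dienyl]-1-oxoisochromane-4-carboxylic acid, via aldol adduct 13 (not isolated)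
Conditions: 7 (1 equiv), 12 (1.2 equiv), catalyst Q (5 mol%), dry MTBE, −15 °C; cold aq citric acid
Reagents that add atoms: none
Why: Proposed new method: the quinuclidine nitrogen of Q removes a proton from C4 of 7 (a carbon acid flanked by the arene and an anhydride carbonyl), the squaramide N–H pair binds the aldehyde oxygen of 12, and the ion-paired enolate adds 1,2 to the carbonyl carbon, which forms the C3–C4 bond of aldol adduct 13. The C3 alkoxide of 13 then attacks the aryl-bound carbonyl C1 in a 6-exo-trig acyl transfer that closes the lactone ring O2–C1–C8a–C4a–C4–C3, opens the anhydride ring and leaves the other carbonyl as the carboxylate on C4, so the aldol step cannot revert. The closest known reaction type is the cinchona-squaramide-catalysed formal cycloaddition of homophthalic anhydride with aryl and alkyl aldehydes, which has not been shown with a conjugated 2,4-dienal or with an anhydride carrying a silyloxy group next to C1. C3 is controlled by the catalyst, whose hydrogen-bond and ion-pair contacts leave one enantioface of the bound aldehyde open to the enolate, whereas C4 is controlled by the substrate (the dienyl and carboxyl groups are expected to settle trans on the new ring) and is erased in step 10, so either C4 epimer serves. The step needs 1,2- over 1,4- and 1,6-addition and acyl transfer to C1 rather than to the carbonyl next to C4: only the 1,2-adduct carries an alkoxide that can be trapped by lactonisation, while conjugate adducts of the stabilised enolate can revert, and attack on the other carbonyl would give a strained four-membered lactone instead of the six-membered ring. The dienylic C3–O2 bond is thus made at −15 °C without acid, Lewis acid or zerovalent palladium, so no pentadienyl cation or allyl-metal pathway can scramble C3.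

Step 9
Reactants: 14 (3S,4R)-8-[(tert-butyldimethylsilyl)oxy]-3-[(1E,3E)-heptadeca-1,3-dienyl]-1-oxoisochromane-4-carboxylic acid
Product: 15 1,3-dioxoisoindolin-2-yl (3S,4R)-8-[(tert-butyldimethylsilyl)oxy]-3-[(1E,3E)-heptadeca-1,3-dienyl]-1-oxoisochromane-4-carboxylate
Conditions: N-hydroxyphthalimide (1.1 equiv), DIC (1.1 equiv), CH2Cl2, 0 °C, no amine base, no DMAP
Reagents that add atoms: N-hydroxyphthalimide O=C1c2ccccc2C(=O)N1O
Why: Carbodiimide (Steglich-type) esterification in which the O-acylisourea of 14 is intercepted by the acidic N–OH group, and leaving out amine base keeps the strongly acidified C4–H from starting an E1cB opening of the lactone, while epimerisation at C4 would be of no consequence.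

Step 10
Reactants: 15 1,3-dioxoisoindolin-2-yl (3S,4R)-8-[(tert-butyldimethylsilyl)oxy]-3-[(1E,3E)-heptadeca-1,3-dienyl]-1-oxoisochromane-4-carboxylate
Product: 16 (3R)-8-[(tert-butyldimethylsilyl)oxy]-3-[(1E,3E)-heptadeca-1,3-dienyl]isochroman-1-one
Conditions: Hantzsch ester (diethyl 2,6-dimethyl-1,4-dihydropyridine-3,5-dicarboxylate, 3 equiv), Ru(bpy)3(PF6)2 (1 mol%; bpy = 2,2'-bipyridine), degassed concentrated CH2Cl2, blue LEDs, 20 °C
Reagents that add atoms: none
Why: Photoredox reductive decarboxylation of a redox-active N-(acyloxy)phthalimide, in which electron transfer from the reduced ruthenium complex cleaves the N–O bond, loss of CO2 gives the benzylic C4 radical, and hydrogen-atom transfer from the excess Hantzsch ester is expected to outrun reduction to the anion, acyloxy migration and cyclisation onto the diene, so that C3 and both alkenes are untouched while the C4 centre disappears.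

Step 11
Reactants: 16 (3R)-8-[(tert-butyldimethylsilyl)oxy]-3-[(1E,3E)-heptadeca-1,3-dienyl]isochroman-1-one
Product: 17 (3R)-3-[(1E,3E)-heptadeca-1,3-dienyl]-8-hydroxyisochroman-1-one (CNP0165705.1)
Conditions: Bu4NF (1.2 equiv), AcOH (1.2 equiv), THF, 0 °C
Reagents that add atoms: none
Why: Fluoride-induced cleavage of the aryl Si–O bond is driven by the strong Si–F bond, and the acetic acid buffer protonates the phenoxide at once, so the lactone and the dienylic C3–O2 bond meet neither base nor acid strong enough to open or ionise them.

Compound list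
1 | 2-methoxy-6-methylbenzoic acid | COc1cccc(C)c1C(=O)O | starting material
2 | 2-methoxy-6-(2-methoxy-2-oxoethyl)benzoic acid (methyl half-ester, present as its lithium salt) | COC(=O)Cc1cccc(OC)c1C(=O)O | intermediate (not isolated)
3 | 2-(carboxymethyl)-6-methoxybenzoic acid (3-methoxyhomophthalic acid) | COc1cccc(CC(=O)O)c1C(=O)O | intermediate
4 | 2-(carboxymethyl)-6-hydroxybenzoic acid (3-hydroxyhomophthalic acid) | Oc1cccc(CC(=O)O)c1C(=O)O | intermediate
5 | tert-butyldimethylsilyl 2-[(tert-butyldimethylsilyl)oxy]-6-{2-[(tert-butyldimethylsilyl)oxy]-2-oxoethyl}benzoate | CC(C)(C)[Si](C)(C)OC(=O)Cc1cccc(O[Si](C)(C)C(C)(C)C)c1C(=O)O[Si](C)(C)C(C)(C)C | intermediate (not isolated)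
6 | 2-[(tert-butyldimethylsilyl)oxy]-6-(carboxymethyl)benzoic acid | CC(C)(C)[Si](C)(C)Oc1cccc(CC(=O)O)c1C(=O)O | intermediate
7 | 8-[(tert-butyldimethylsilyl)oxy]isochromane-1,3-dione | O=C1Cc2cccc(O[Si](C)(C)C(C)(C)C)c2C(=O)O1 | intermediate
8 | tetradecanal | CCCCCCCCCCCCCC=O | starting material
9 | triethyl (E)-4-phosphonocrotonate [ethyl (E)-4-(diethoxyphosphoryl)but-2-enoate] | CCOC(=O)/C=C/CP(=O)(OCC)OCC | starting material
10 | ethyl (2E,4E)-octadeca-2,4-dienoate | CCCCCCCCCCCCC/C=C/C=C/C(=O)OCC | intermediate
11 | (2E,4E)-octadeca-2,4-dien-1-ol | CCCCCCCCCCCCC/C=C/C=C/CO | intermediate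
12 | (2E,4E)-octadeca-2,4-dienal | CCCCCCCCCCCCC/C=C/C=C/C=O | intermediate
13 | (4R)-8-[(tert-butyldimethylsilyl)oxy]-4-[(1S,2E,4E)-1-hydroxyoctadeca-2,4-dienyl]isochromane-1,3-dione (aldol adduct, present as the alkoxide ion-paired with the catalyst) | CCCCCCCCCCCCC/C=C/C=C/[C@H](O)[C@@H]1C(=O)OC(=O)c2c(O[Si](C)(C)C(C)(C)C)cccc12 | intermediate (not isolated)
14 | (3S,4R)-8-[(tert-butyldimethylsilyl)oxy]-3-[(1E,3E)-heptadeca-1,3-dienyl]-1-oxoisochromane-4-carboxylic acid (trans) | CCCCCCCCCCCCC/C=C/C=C/[C@H]1[C@H](C(=O)O)c2cccc(O[Si](C)(C)C(C)(C)C)c2C(=O)O1 | intermediate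
15 | 1,3-dioxoisoindolin-2-yl (3S,4R)-8-[(tert-butyldimethylsilyl)oxy]-3-[(1E,3E)-heptadeca-1,3-dienyl]-1-oxoisochromane-4-carboxylate | CCCCCCCCCCCCC/C=C/C=C/[C@H]1[C@H](C(=O)ON3C(=O)c4ccccc4C3=O)c2cccc(O[Si](C)(C)C(C)(C)C)c2C(=O)O1 | intermediate
16 | (3R)-8-[(tert-butyldimethylsilyl)oxy]-3-[(1E,3E)-heptadeca-1,3-dienyl]isochroman-1-one | CCCCCCCCCCCCC/C=C/C=C/[C@H]1Cc2cccc(O[Si](C)(C)C(C)(C)C)c2C(=O)O1 | intermediate
17 | (3R)-3-[(1E,3E)-heptadeca-1,3-dienyl]-8-hydroxyisochroman-1-one | CCCCCCCCCCCCC/C=C/C=C/[C@H]1Cc2cccc(O)c2C(=O)O1 | target

Total step count: 11.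
Longest linear sequence: 8 steps (steps 1–4 and 8–11, from 1); the dienal arm (steps 5–7) joins at step 8.

Steps most likely to fail

1. Step 8 (carries the label). Three processes could defeat it:
- conjugate (1,4- or 1,6-) addition of the enolate to the dienal;
- weak discrimination between the faces of a slim conjugated aldehyde;
- slow acyl transfer at C1 beside the silyloxy group, so that the aldol step reverts.

Fallback, from known reactions only, setting out from 1 and 10 and returning at 17. Acid 1 is demethylated with BBr3 to 2-hydroxy-6-methylbenzoic acid F1, which is condensed with acetone (trifluoroacetic anhydride, trifluoroacetic acid) to 2,2,5-trimethyl-4H-1,3-benzodioxin-4-one F2. Ester 10 is converted with N,O-dimethylhydroxylamine hydrochloride and i-PrMgCl into the Weinreb amide (2E,4E)-N-methoxy-N-methyloctadeca-2,4-dienamide F3. Lateral lithiation of F2 with LiN(i-Pr)2 at −78 °C and acylation by F3 should give the ketone 2,2-dimethyl-5-[(3E,5E)-2-oxononadeca-3,5-dienyl]-4H-1,3-benzodioxin-4-one F4. Corey–Bakshi–Shibata reduction with the (S)-oxazaborolidine and catecholborane at low temperature, the dienyl group acting as the large substituent, is expected to give the carbinol 5-[(2R,3E,5E)-2-hydroxynonadeca-3,5-dienyl]-2,2-dimethyl-4H-1,3-benzodioxin-4-one F5. A catalytic amount of NaH in THF then lets the alkoxide attack the dioxinone carbonyl; this closes the lactone, releases acetone and frees the 8-hydroxy group, giving 17 directly.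

2. Step 10. Three processes could compete with hydrogen transfer:
- reduction of the C4 radical to the benzylic anion, which would expel the C3 carboxylate (E1cB ring opening);
- migration of the lactone oxygen from C3 to C4, pulled by formation of a pentadienyl radical;
- attack of the radical on the diene.

Fallback, setting out from 14 and returning at 16: a non-reductive radical chain replaces electron transfer. Acid 14 is coupled with N-hydroxypyridine-2-thione (DCC, CH2Cl2, 0 °C, dark) to the thiohydroxamate ester 2-thioxopyridin-1(2H)-yl (3S,4R)-8-[(tert-butyldimethylsilyl)oxy]-3-[(1E,3E)-heptadeca-1,3-dienyl]-1-oxoisochromane-4-carboxylate F6. F6 is irradiated with visible light at 0 °C in the presence of a large excess of tert-butyl thiol (Barton reductive decarboxylation). No electron donor is present, so the anionic pathway is closed and the C4 radical is quenched by the thiol.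

3. Step 9. Activation of the carboxyl makes C4–H acidic enough for the isourea or urea to act as base and open the lactone by E1cB, or the O-acylisourea rearranges to the N-acylurea.

Fallback, setting out from 14 and returning at 16, with no acyl activation and no new compound. The carboxylate of 14 (2,4,6-collidine) is oxidised under blue light by the excited photocatalyst Ir[dF(CF3)ppy]2(dtbbpy)PF6, with a hindered aryl thiol (2,4,6-triisopropylbenzenethiol) as hydrogen-atom-transfer co-catalyst. Loss of CO2 gives the same C4 radical, which takes hydrogen from the thiol. This is the known photocatalytic hydrodecarboxylation of free arylacetic acids.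

Further compounds
F1 | step 8 | 2-hydroxy-6-methylbenzoic acid | Cc1cccc(O)c1C(=O)O
F2 | step 8 | 2,2,5-trimethyl-4H-1,3-benzodioxin-4-one | Cc1cccc2OC(C)(C)OC(=O)c12
F3 | step 8 | (2E,4E)-N-methoxy-N-methyloctadeca-2,4-dienamide | CCCCCCCCCCCCC/C=C/C=C/C(=O)N(C)OC
F4 | step 8 | 2,2-dimethyl-5-[(3E,5E)-2-oxononadeca-3,5-dienyl]-4H-1,3-benzodioxin-4-one | CCCCCCCCCCCCC/C=C/C=C/C(=O)Cc1cccc2OC(C)(C)OC(=O)c12
F5 | step 8 | 5-[(2R,3E,5E)-2-hydroxynonadeca-3,5-dienyl]-2,2-dimethyl-4H-1,3-benzodioxin-4-one | CCCCCCCCCCCCC/C=C/C=C/[C@H](O)Cc1cccc2OC(C)(C)OC(=O)c12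
F6 | step 10 | 2-thioxopyridin-1(2H)-yl (3S,4R)-8-[(tert-butyldimethylsilyl)oxy]-3-[(1E,3E)-heptadeca-1,3-dienyl]-1-oxoisochromane-4-carboxylate | CCCCCCCCCCCCC/C=C/C=C/[C@H]1[C@H](C(=O)ON3C=CC=CC3=S)c2cccc(O[Si](C)(C)C(C)(C)C)c2C(=O)O1
F0 | step 9 | none | none
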